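Ring A is built last, on the depside ester itself. It is a resorcinol with hydroxyls on C2 and C4, hydrogen on C3 between them, the ester carbon on C1 and propyl on C6, which is the substitution that results when a vinylketene is united with an ynol ether. Irradiation of diazo enone 14, an unhindered (E)-enoate of ring B phenol 6, with siloxyalkyne 17 should form C1–C2, C2–C3 and C4–C5 and close ring A in one operation. The congested 2,6-disubstituted benzoate therefore never has to be made by esterification. Desilylation and hydrogenolysis finish the synthesis.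

Key step: step 10

Remark: acid 1 is taken as a catalogue compound, and lithium ethynolate 16 is assumed to be silylated on oxygen by the bulky silyl triflate, as its substituted homologues are.

Step 1
Reactants: 1 2,4-dihydroxy-6-propylbenzoic acid
Product: 2 benzyl 4-(benzyloxy)-2-hydroxy-6-propylbenzoate
Conditions: BnBr (2 equiv), K2CO3, DMF, rt
Reagents that add atoms: benzyl bromide, BrCc1ccccc1
Why: O-alkylation (Williamson type) should take the carboxylate and the more acidic, unchelated 4-hydroxyl, while the 2-hydroxyl, hydrogen-bonded to the ester carbonyl, stays free at room temperature.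

Step 2
Reactants: 2 benzyl 4-(benzyloxy)-2-hydroxy-6-propylbenzoate
Product: 3 benzyl 4-(benzyloxy)-3-formyl-2-hydroxy-6-propylbenzoate
Conditions: MgCl2, Et3N, (CH2O)n, MeCN, reflux
Reagents that add atoms: paraformaldehyde (formaldehyde), C=O
Why: Magnesium-mediated ortho-formylation of a phenol delivers formaldehyde only ortho to the free hydroxyl, C3 being the sole open ortho position, and a second formaldehyde oxidizes the hydroxymethyl adduct to the aldehyde.

Step 3
Reactants: 3 benzyl 4-(benzyloxy)-3-formyl-2-hydroxy-6-propylbenzoate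
Product: 4 benzyl 4-(benzyloxy)-3-formyl-2-methoxy-6-propylbenzoate
Conditions: MeI, K2CO3, DMF, 40 °C
Reagents that add atoms: iodomethane, CI
Why: Williamson ether synthesis on the only remaining acidic site, the chelated 2-hydroxyl, should proceed cleanly under carbonate in a dipolar aprotic solvent.

Step 4
Reactants: 4 benzyl 4-(benzyloxy)-3-formyl-2-methoxy-6-propylbenzoate
Product: 6 benzyl 4-(benzyloxy)-3-hydroxy-2-methoxy-6-propylbenzoate, via aryl formate 5 (not isolated)
Conditions: mCPBA, CH2Cl2, 0 °C to rt; then Et3N (cat.), MeOH, rt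
Reagents that add atoms: 3-chloroperoxybenzoic acid, OOC(=O)c1cccc(Cl)c1
Why: In this Baeyer–Villiger (Dakin-type) oxidation the electron-rich aryl group flanked by two alkoxy substituents should migrate in preference to hydrogen, and the resulting formate is methanolysed under conditions too mild to touch the hindered benzyl benzoate.

Step 5
Reactants: 7 butyltriphenylphosphonium bromide
Product: 9 3-(triphenylphosphoranylidene)hexan-2-one, via butylidenetriphenylphosphorane 8 (not isolated)
Conditions: 7 (2 equiv), n-BuLi (2 equiv), THF, 0 °C; AcCl (1 equiv), −78 °C to rt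
Reagents that add atoms: acetyl chloride, CC(Cl)=O
Why: C-acylation of a non-stabilized ylide by an acid chloride followed by transylidation, in which the second equivalent of 8 deprotonates the acylphosphonium salt, should give the stabilized ylide.

Step 6
Reactants: 9 3-(triphenylphosphoranylidene)hexan-2-one, 10 glyoxylic acid monohydrate
Product: 11 (2E)-4-oxo-3-propylpent-2-enoic acid
Conditions: THF, rt to 50 °C
Reagents that add atoms: none
Why: Wittig olefination of the highly reactive glyoxylic aldehyde by an α-branched stabilized ylide should, under reversible oxaphosphetane formation, place the carboxyl trans to the acetyl group and thus set the (E) alkene that the key step needs.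

Step 7
Reactants: 6 benzyl 4-(benzyloxy)-3-hydroxy-2-methoxy-6-propylbenzoate, 11 (2E)-4-oxo-3-propylpent-2-enoic acid
Product: 12 6-(benzyloxy)-3-(benzyloxycarbonyl)-2-methoxy-4-propylphenyl (2E)-4-oxo-3-propylpent-2-enoate
Conditions: DCC, DMAP (cat.), CH2Cl2, 0 °C to rt
Reagents that add atoms: none
Why: Steglich esterification should acylate the hindered phenol because the acyl donor is an unhindered enoic acid, and the (E) acid cannot close to a pseudo-ester.

Step 8
Reactants: 12 6-(benzyloxy)-3-(benzyloxycarbonyl)-2-methoxy-4-propylphenyl (2E)-4-oxo-3-propylpent-2-enoate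
Product: 14 6-(benzyloxy)-3-(benzyloxycarbonyl)-2-methoxy-4-propylphenyl (2E)-5-diazo-4-oxo-3-propylpent-2-enoate, via trifluoroacetyl diketone 13 (not isolated)
Conditions: LiN(SiMe3)2, THF, −78 °C; CF3CO2CH2CF3, −78 °C; aqueous work-up, then MsN3, Et3N, H2O, MeCN, rt
Reagents that add atoms: methanesulfonyl azide, CS(=O)(=O)N=[N+]=[N-] (the N2 of 14); 2,2,2-trifluoroethyl trifluoroacetate, O=C(OCC(F)(F)F)C(F)(F)F (the trifluoroacetyl group of 13, lost again)
Why: Detrifluoroacetylative diazo transfer (Regitz type) enolizes the methyl group, the only α-position, activates it as the trifluoroacetyl diketone and transfers N2 from the sulfonyl azide, which avoids exposing the electron-poor alkene to diazomethane and its dipolar cycloaddition.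

Step 9
Reactants: 15 ethyl dibromoacetate
Product: 17 (triisopropylsilyloxy)acetylene, via lithium ethynolate 16 (not isolated)
Conditions: t-BuLi (4 equiv), THF, −78 to 0 °C; i-Pr3SiOTf (2 equiv), −78 °C
Reagents that add atoms: triisopropylsilyl trifluoromethanesulfonate, CC(C)[Si](OS(=O)(=O)C(F)(F)F)(C(C)C)C(C)C
Why: Ynolate formation by ester dianion cleavage relies on two bromine–lithium exchanges to give the dianion, which expels ethoxide, and the bulky, hard silyl triflate should then trap the ynolate on oxygen.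

Step 10
Reactants: 14 6-(benzyloxy)-3-(benzyloxycarbonyl)-2-methoxy-4-propylphenyl (2E)-5-diazo-4-oxo-3-propylpent-2-enoate, 17 (triisopropylsilyloxy)acetylene
Product: 22 benzyl 4-(benzyloxy)-3-{[2-hydroxy-6-propyl-4-(triisopropylsilyloxy)benzoyl]oxy}-2-methoxy-6-propylbenzoate, via vinylketene 18 (not isolated), via vinylcyclobutenone 19 (not isolated), via dienylketene 20 (not isolated), via cyclohexadienone 21 (not isolated)
Conditions: 17 (2 equiv), hν (300–350 nm, Pyrex), ClCH2CH2Cl, rt; then 80 °C
Reagents that add atoms: none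
Why: Light expels N2 from 14 and the alkenyl group shifts to the carbene carbon (photochemical Wolff rearrangement) to give vinylketene 18, whose carbonyl carbon bonds to the unsubstituted, nucleophilic carbon of 17 while the ketene α-carbon bonds to the siloxy carbon, so the [2+2] cycloaddition forms C2–C3 and C4–C5 in cyclobutenone 19. Conrotatory 4-electron opening of 19 gives dienylketene 20, and its disrotatory 6-electron electrocyclization forms C1–C2 and closes ring A as dienone 21, which enolizes to the phenol. This is the diazo ketone version of the Danheiser benzannulation, established for diazo enones with carbon substituents and applied here to an enone whose β-carbon carries an aryl ester; the ester should make the ketene more electrophilic towards the ynol ether and sits at the outward position of the closing triene. No stereocentre results, since the sp3 centres of 19 and 21 are erased on aromatization. The step needs one regiochemistry, secured by the polarization of the ynol ether (the siloxy carbon becomes C4 and the ketene oxygen the C2 hydroxyl), and retention of the (E) alkene, which holds the ester carbonyl trans to the ketene so that oxa-electrocyclization to a 2-pyranone is geometrically excluded. Long-wavelength light and an excess of 17 are chosen to limit E/Z isomerization and photo-Fries cleavage before the ketene is trapped.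

Step 11
Reactants: 22 benzyl 4-(benzyloxy)-3-{[2-hydroxy-6-propyl-4-(triisopropylsilyloxy)benzoyl]oxy}-2-methoxy-6-propylbenzoate
Product: 23 benzyl 4-(benzyloxy)-3-[(2,4-dihydroxy-6-propylbenzoyl)oxy]-2-methoxy-6-propylbenzoate
Conditions: HF·pyridine, THF, 0 °C to rt
Reagents that add atoms: none
Why: Fluoride-mediated desilylation should cleave the aryl silyl ether of the acidic 4-phenol under buffered conditions that leave the depside ester and the benzyl groups intact.

Step 12
Reactants: 23 benzyl 4-(benzyloxy)-3-[(2,4-dihydroxy-6-propylbenzoyl)oxy]-2-methoxy-6-propylbenzoate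
Product: 24 3-[(2,4-dihydroxy-6-propylbenzoyl)oxy]-4-hydroxy-2-methoxy-6-propylbenzoic acid
Conditions: H2 (1 atm), Pd/C, EtOAc, rt
Reagents that add atoms: none
Why: Catalytic hydrogenolysis should remove the benzyl ether and the benzyl ester in a neutral solvent without reducing the aryl ester bond of the depside.

Compound list
1 | 2,4-dihydroxy-6-propylbenzoic acid | CCCc1cc(O)cc(O)c1C(=O)O | starting material
2 | benzyl 4-(benzyloxy)-2-hydroxy-6-propylbenzoate | CCCc1cc(OCc2ccccc2)cc(O)c1C(=O)OCc1ccccc1 | intermediate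
3 | benzyl 4-(benzyloxy)-3-formyl-2-hydroxy-6-propylbenzoate | CCCc1cc(OCc2ccccc2)c(C=O)c(O)c1C(=O)OCc1ccccc1 | intermediate
4 | benzyl 4-(benzyloxy)-3-formyl-2-methoxy-6-propylbenzoate | CCCc1cc(OCc2ccccc2)c(C=O)c(OC)c1C(=O)OCc1ccccc1 | intermediate
5 | benzyl 4-(benzyloxy)-3-(formyloxy)-2-methoxy-6-propylbenzoate | CCCc1cc(OCc2ccccc2)c(OC=O)c(OC)c1C(=O)OCc1ccccc1 | intermediate
6 | benzyl 4-(benzyloxy)-3-hydroxy-2-methoxy-6-propylbenzoate | CCCc1cc(OCc2ccccc2)c(O)c(OC)c1C(=O)OCc1ccccc1 | intermediate
7 | butyltriphenylphosphonium bromide | CCCC[P+](c1ccccc1)(c1ccccc1)c1ccccc1.[Br-] | starting material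
8 | butylidenetriphenylphosphorane | CCCC=P(c1ccccc1)(c1ccccc1)c1ccccc1 | intermediate
9 | 3-(triphenylphosphoranylidene)hexan-2-one | CCCC(C(C)=O)=P(c1ccccc1)(c1ccccc1)c1ccccc1 | intermediate
10 | glyoxylic acid monohydrate (2,2-dihydroxyacetic acid) | OC(O)C(=O)O | starting material
11 | (2E)-4-oxo-3-propylpent-2-enoic acid | CCC/C(C(C)=O)=C\C(=O)O | intermediate
12 | 6-(benzyloxy)-3-(benzyloxycarbonyl)-2-methoxy-4-propylphenyl (2E)-4-oxo-3-propylpent-2-enoate | CCC/C(C(C)=O)=C\C(=O)Oc1c(OCc2ccccc2)cc(CCC)c(C(=O)OCc2ccccc2)c1OC | intermediate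
13 | 6-(benzyloxy)-3-(benzyloxycarbonyl)-2-methoxy-4-propylphenyl (2E)-6,6,6-trifluoro-4,6-dioxo-3-propylhex-2-enoate (drawn as the diketo tautomer) | CCC/C(C(=O)CC(=O)C(F)(F)F)=C\C(=O)Oc1c(OCc2ccccc2)cc(CCC)c(C(=O)OCc2ccccc2)c1OC | intermediate
14 | 6-(benzyloxy)-3-(benzyloxycarbonyl)-2-methoxy-4-propylphenyl (2E)-5-diazo-4-oxo-3-propylpent-2-enoate | CCC/C(C(=O)C=[N+]=[N-])=C\C(=O)Oc1c(OCc2ccccc2)cc(CCC)c(C(=O)OCc2ccccc2)c1OC | intermediate
15 | ethyl dibromoacetate | CCOC(=O)C(Br)Br | starting material
16 | lithium ethynolate | [Li+].[O-]C#C | intermediate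
17 | (triisopropylsilyloxy)acetylene | C#CO[Si](C(C)C)(C(C)C)C(C)C | intermediate
18 | 6-(benzyloxy)-3-(benzyloxycarbonyl)-2-methoxy-4-propylphenyl (2E)-5-oxo-3-propylpenta-2,4-dienoate | CCC/C(C=C=O)=C\C(=O)Oc1c(OCc2ccccc2)cc(CCC)c(C(=O)OCc2ccccc2)c1OC | intermediate
19 | 6-(benzyloxy)-3-(benzyloxycarbonyl)-2-methoxy-4-propylphenyl (2E)-3-[4-oxo-2-(triisopropylsilyloxy)cyclobut-2-en-1-yl]hex-2-enoate (racemic) | CCC/C(C1C(=O)C=C1O[Si](C(C)C)(C(C)C)C(C)C)=C\C(=O)Oc1c(OCc2ccccc2)cc(CCC)c(C(=O)OCc2ccccc2)c1OC | intermediate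
20 | 6-(benzyloxy)-3-(benzyloxycarbonyl)-2-methoxy-4-propylphenyl (2E,4E)-7-oxo-3-propyl-5-(triisopropylsilyloxy)hepta-2,4,6-trienoate | CCC/C(/C=C(\C=C=O)O[Si](C(C)C)(C(C)C)C(C)C)=C\C(=O)Oc1c(OCc2ccccc2)cc(CCC)c(C(=O)OCc2ccccc2)c1OC | intermediate
21 | 6-(benzyloxy)-3-(benzyloxycarbonyl)-2-methoxy-4-propylphenyl 6-oxo-2-propyl-4-(triisopropylsilyloxy)cyclohexa-2,4-diene-1-carboxylate (racemic) | CCCC1=CC(O[Si](C(C)C)(C(C)C)C(C)C)=CC(=O)C1C(=O)Oc1c(OCc2ccccc2)cc(CCC)c(C(=O)OCc2ccccc2)c1OC | intermediate
22 | benzyl 4-(benzyloxy)-3-{[2-hydroxy-6-propyl-4-(triisopropylsilyloxy)benzoyl]oxy}-2-methoxy-6-propylbenzoate | CCCc1cc(O[Si](C(C)C)(C(C)C)C(C)C)cc(O)c1C(=O)Oc1c(OCc2ccccc2)cc(CCC)c(C(=O)OCc2ccccc2)c1OC | intermediate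
23 | benzyl 4-(benzyloxy)-3-[(2,4-dihydroxy-6-propylbenzoyl)oxy]-2-methoxy-6-propylbenzoate | CCCc1cc(O)cc(O)c1C(=O)Oc1c(OCc2ccccc2)cc(CCC)c(C(=O)OCc2ccccc2)c1OC | intermediate
24 | 3-[(2,4-dihydroxy-6-propylbenzoyl)oxy]-4-hydroxy-2-methoxy-6-propylbenzoic acid | CCCc1cc(O)cc(O)c1C(=O)Oc1c(O)cc(CCC)c(C(=O)O)c1OC | target

Total step count: 12. Longest linear sequence: 9 steps (steps 1, 2, 3, 4, 7, 8, 10, 11, 12).

Steps most likely to fail

Step 10. The enoate may isomerize E to Z under irradiation, and the (Z)-vinylketene would then close through the ester oxygen to a 2-pyranone. The aryl ester may also undergo photo-Fries cleavage, or untrapped ketene may acylate the product phenol. The fallback is a classical depside esterification that sets out from 1 and 6 and comes back at 24. Exhaustive benzylation of 1 (BnBr, K2CO3, DMF, 60 °C) would give benzyl 2,4-bis(benzyloxy)-6-propylbenzoate F1. Saponification (KOH, aqueous DMSO, 90 °C) would give 2,4-bis(benzyloxy)-6-propylbenzoic acid F2. Condensation of F2 with phenol 6 through the mixed trifluoroacetic anhydride (TFAA, toluene, rt) would give benzyl 4-(benzyloxy)-3-{[2,4-bis(benzyloxy)-6-propylbenzoyl]oxy}-2-methoxy-6-propylbenzoate F3. Hydrogenolysis of all four benzyl groups (H2, Pd/C, EtOAc) would then give 24.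

Step 8. The lithium enolate may add in Michael or Claisen fashion to the ene-dicarbonyl unit or the aryl ester of a second molecule, and the aryl ester may be cleaved during the amine and water treatment. The fallback avoids a metal enolate; it sets out from 12 and comes back at 14. Soft enolization (Me3SiOTf, Et3N, CH2Cl2, 0 °C) would give 6-(benzyloxy)-3-(benzyloxycarbonyl)-2-methoxy-4-propylphenyl (2E)-3-propyl-4-(trimethylsilyloxy)penta-2,4-dienoate F4. Bromination at the terminal carbon (NBS, THF, −78 °C) would give 6-(benzyloxy)-3-(benzyloxycarbonyl)-2-methoxy-4-propylphenyl (2E)-5-bromo-4-oxo-3-propylpent-2-enoate F5. Substitution by N,N'-ditosylhydrazine with double sulfinate elimination (DBU, THF, 0 °C) would give 14.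

Step 9. tert-Butyllithium may deprotonate the α-carbon of 15 in competition with bromine–lithium exchange, and the unhindered parent ynolate may be silylated on carbon to a silylketene. The fallback replaces the silyl ynol ether by a tert-butyl ynol ether; it sets out from 14 and comes back at 23. KOt-Bu and trichloroethylene (THF, −78 °C to rt) would give tert-butyl (E)-1,2-dichlorovinyl ether F6. n-BuLi (2 equiv, −78 °C) would convert it to lithium tert-butoxyacetylide F7, and a methanol quench would give tert-butoxyacetylene F8. Benzannulation of 14 with F8 under the conditions of step 10, with excess alkyne evaporated before heating, would give benzyl 4-(benzyloxy)-3-{[4-(tert-butoxy)-2-hydroxy-6-propylbenzoyl]oxy}-2-methoxy-6-propylbenzoate F9. Cleavage of its tert-butyl ether (TFA, CH2Cl2, 0 °C) would give 23.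

Further compounds
F1 | step 10 | benzyl 2,4-bis(benzyloxy)-6-propylbenzoate | CCCc1cc(OCc2ccccc2)cc(OCc2ccccc2)c1C(=O)OCc1ccccc1
F2 | step 10 | 2,4-bis(benzyloxy)-6-propylbenzoic acid | CCCc1cc(OCc2ccccc2)cc(OCc2ccccc2)c1C(=O)O
F3 | step 10 | benzyl 4-(benzyloxy)-3-{[2,4-bis(benzyloxy)-6-propylbenzoyl]oxy}-2-methoxy-6-propylbenzoate | CCCc1cc(OCc2ccccc2)cc(OCc2ccccc2)c1C(=O)Oc1c(OCc2ccccc2)cc(CCC)c(C(=O)OCc2ccccc2)c1OC
F4 | step 8 | 6-(benzyloxy)-3-(benzyloxycarbonyl)-2-methoxy-4-propylphenyl (2E)-3-propyl-4-(trimethylsilyloxy)penta-2,4-dienoate | CCC/C(C(=C)O[Si](C)(C)C)=C\C(=O)Oc1c(OCc2ccccc2)cc(CCC)c(C(=O)OCc2ccccc2)c1OC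
F5 | step 8 | 6-(benzyloxy)-3-(benzyloxycarbonyl)-2-methoxy-4-propylphenyl (2E)-5-bromo-4-oxo-3-propylpent-2-enoate | CCC/C(C(=O)CBr)=C\C(=O)Oc1c(OCc2ccccc2)cc(CCC)c(C(=O)OCc2ccccc2)c1OC
F6 | step 9 | tert-butyl (E)-1,2-dichlorovinyl ether | CC(C)(C)O/C(Cl)=C\Cl
F7 | step 9 | lithium tert-butoxyacetylide | [Li+].[C-]#COC(C)(C)C
F8 | step 9 | tert-butoxyacetylene | CC(C)(C)OC#C
F9 | step 9 | benzyl 4-(benzyloxy)-3-{[4-(tert-butoxy)-2-hydroxy-6-propylbenzoyl]oxy}-2-methoxy-6-propylbenzoate | CCCc1cc(OC(C)(C)C)cc(O)c1C(=O)Oc1c(OCc2ccccc2)cc(CCC)c(C(=O)OCc2ccccc2)c1OC
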